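The synthesis depends on cutting two bonds of the spiro[4.5]decene at once: C9–C10 in the cyclohexene and C4–C5 in the cyclopentane. The feature exploited is the array C9(OH)–C10–C5, whose spiro atom C5 adjoins C1. A C5=C10 alkene can add to a C9 aldehyde, and the charge left on C5 can draw C4 over from a C1 cyclobutanol. One Lewis acid step therefore closes the cyclohexene, enlarges cyclobutane to cyclopentanone, and sets C5 and C9. Its precursor is a (Z)-2-methylenal linked through C6 to a 1-alkenyl-2-methylcyclobutanol triethylsilyl ether. The C1 ketone that appears then accepts the side chain.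

Key step: step 8

Remark: the locants C1–C10 of the final spiro[4.5]decene and C1'–C6' of its side chain (C1' on C1, C6' bearing the acetate) are used for the same atoms in all intermediates; TMS, TES and TBS are trimethylsilyl, triethylsilyl and tert-butyldimethylsilyl.

Design choices around the key step:
- The C1 oxygen carries TES. This group survives the oxidation to the enal and chromatography, still leaves easily in the rearrangement, and by its bulk stays clear of the C6 chain.
- C4 is brought in enantiopure from (S)-lactate, so no volatile ketone has to be resolved.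
- The enal is made last and used cold, with a hindered pyridine as acid scavenger.

Step 1
Reactants: 1 ethyl (S)-lactate
Product: 2 ethyl (2S)-2-(trimethylsilyloxy)propanoate
Conditions: TMSCl, Et3N, CH2Cl2, 0 °C → rt
Reagents that add atoms: chlorotrimethylsilane, C[Si](C)(C)Cl
Why: Routine O-silylation masks the hydroxyl group against the Grignard reagent of step 2 without touching the stereocentre, and the small silyl group falls off again in the acidic work-up of that step.

Step 2
Reactants: 2 ethyl (2S)-2-(trimethylsilyloxy)propanoate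
Product: 4 1-[(1S)-1-hydroxyethyl]cyclopropan-1-ol, via silyl ether 3 (not isolated)
Conditions: EtMgBr (3 equiv), Ti(OiPr)4 (cat.), Et2O–THF, 0 °C → rt; then 1 M H2SO4, 0 °C
Reagents that add atoms: ethylmagnesium bromide, CC[Mg]Br
Why: Kulinkovich cyclopropanation, in which the titanacyclopropane made from EtMgBr acts as a 1,2-dicarbanion toward the ester, is well known for O-protected α-hydroxy esters and leaves the carbinol stereocentre as it is.

Step 3
Reactants: 4 1-[(1S)-1-hydroxyethyl]cyclopropan-1-ol
Product: 6 (S)-2-methylcyclobutanone, via mesylate 5 (not isolated)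
Conditions: MsCl (1.05 equiv), Et3N, CH2Cl2, −20 °C → rt; distil, keep as a dry Et2O solution
Reagents that add atoms: none
Why: Pinacol-type ring expansion of an α-hydroxycyclopropylcarbinyl sulfonate, in which the secondary alcohol is mesylated selectively and a ring C–C bond migrates anti to the leaving group, so that inversion at the carbinol carbon turns the (S)-lactate centre into the (S)-configured C4.

Step 4
Reactants: 7 propargyl alcohol; 8 2,3-dibromopropene
Product: 10 (2Z)-5-bromo-2-methylhexa-2,5-dien-1-ol, via magnesacycle 9 (not isolated)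
Conditions: MeMgBr (3 equiv), CuI (cat.), THF, −10 °C → rt; then 8 (2.5 equiv), 0 °C → rt
Reagents that add atoms: methylmagnesium bromide, C[Mg]Br
Why: Copper-catalysed anti-carbomagnesiation of the propargylic alkoxide puts methyl on the inner carbon (C8) and magnesium on the terminal carbon (C7) cis to CH2O in a five-membered chelate, and copper-catalysed allylation of this alkenyl Grignard reagent with retention fixes the Z geometry of C7=C8.

Step 5
Reactants: 10 (2Z)-5-bromo-2-methylhexa-2,5-dien-1-ol; 6 (S)-2-methylcyclobutanone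
Product: 12 (1R,2S)-1-[(4Z)-6-hydroxy-5-methylhexa-1,4-dien-2-yl]-2-methylcyclobutan-1-ol, via dilithio species 11 (not isolated)
Conditions: 10 (1.2 equiv), MeLi then t-BuLi (2 equiv per bromide), Et2O, −78 °C; then 6, −78 °C; H2O
Reagents that add atoms: none
Why: Bromine–lithium exchange on the lithium alkoxide gives the alkenyllithium, which adds 1,2 to the strained and therefore very electrophilic ketone from the face anti to the C4 methyl group, so that the new C1–O bond stands cis to that methyl group (1R) and the minor epimer can be removed by chromatography.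

Step 6
Reactants: 12 (1R,2S)-1-[(4Z)-6-hydroxy-5-methylhexa-1,4-dien-2-yl]-2-methylcyclobutan-1-ol
Product: 13 (1R,2S)-2-methyl-1-[(4Z)-5-methyl-6-(triethylsilyloxy)hexa-1,4-dien-2-yl]-1-(triethylsilyloxy)cyclobutane
Conditions: Et3SiOTf (2.5 equiv), 2,6-lutidine, CH2Cl2, −78 → 0 °C
Reagents that add atoms: triethylsilyl triflate, CC[Si](CC)(CC)OS(=O)(=O)C(F)(F)F
Why: A silyl triflate buffered by a hindered pyridine silylates the primary and also the tertiary hydroxyl group without ionising the allylic cyclobutanol.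

Step 7
Reactants: 13 (1R,2S)-2-methyl-1-[(4Z)-5-methyl-6-(triethylsilyloxy)hexa-1,4-dien-2-yl]-1-(triethylsilyloxy)cyclobutane
Product: 14 (2Z)-2-methyl-5-[(1R,2S)-2-methyl-1-(triethylsilyloxy)cyclobutyl]hexa-2,5-dienal
Conditions: (COCl)2, DMSO, CH2Cl2, −78 → −40 °C; then Et3N, −78 → −20 °C
Reagents that add atoms: none
Why: Under Swern conditions the activated sulfoxide cleaves a primary triethylsilyl ether and oxidises it directly to the aldehyde while tertiary silyl ethers stay intact, a known selective oxidation of silyl ethers, and the low temperature keeps the Z geometry of C7=C8.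

Step 8
Reactants: 14 (2Z)-2-methyl-5-[(1R,2S)-2-methyl-1-(triethylsilyloxy)cyclobutyl]hexa-2,5-dienal
Product: 16 (4S,5S,9S)-9-hydroxy-4,8-dimethylspiro[4.5]dec-7-en-1-one, via C5 cation 15 (not isolated)
Conditions: SnCl4 (1.2 equiv), 2,6-di-tert-butyl-4-methylpyridine (0.3 equiv), CH2Cl2 (0.01 M), −78 °C; then Et3N–MeOH, aq. NaHCO3
Reagents that add atoms: none
Why: SnCl4 binds the aldehyde oxygen, the CH2 terminus C10 of the 1,1-disubstituted alkene adds to C9, and the charge that builds up on C5 (zwitterion 15) is quenched by the 1,2-shift of C4 from C1 to C5, which releases the cyclobutane strain, unveils the C1 ketone and expels the silyl group as Et3SiCl. The closest known reaction type is the pinacol-terminated Prins cyclisation of 1-alkenylcycloalkanol silyl ethers, including cyclobutanols that expand to spiro cyclopentanones; here a Lewis-acid-bound enal takes the place of the usual oxocarbenium ion. The cyclohexene closes in the 6-endo-trig mode at the C5=C10 alkene (exo at the carbonyl group), while the cyclopentanone arises by four-to-five ring expansion and not by a cyclisation. C5 is controlled by the C1 carbinol centre: the bulky silyloxy group avoids the C6 chain and lies near the alkene plane on the =CH2 side, C4 stands perpendicular to that plane and moves with retention to the face of C5 opposite to the incoming C9, so that C10 ends cis and C6 trans to the C4 methyl group. C9 is controlled by tin, whose second free site can hold the C1 oxygen, so that C9–O sits pseudoaxial on the C1 side of the new ring and away from migrating C4. The step needs 1,2-attack on an intact Z-enal and migration of C4 rather than C2: conjugate attack at C7 would need a four-membered ring, the cis arrangement of C6 and C9 on C7=C8 is what allows closure and is preserved by −78 °C, short contact and the acid scavenger, and the more substituted C4 is the better migrating carbon.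

Step 9
Reactants: 16 (4S,5S,9S)-9-hydroxy-4,8-dimethylspiro[4.5]dec-7-en-1-one
Product: 17 (4S,5S,9S)-9-(tert-butyldimethylsilyloxy)-4,8-dimethylspiro[4.5]dec-7-en-1-one
Conditions: TBSCl, imidazole, DMF, rt
Reagents that add atoms: tert-butyldimethylsilyl chloride, CC(C)(C)[Si](C)(C)Cl
Why: Standard silylation of the secondary allylic alcohol protects C9–OH against the bases and hydrides to come, stops hemiketal formation with the C1 ketone, and adds bulk on the C10 face of the five-membered ring that helps the equilibration in step 11.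

Step 10
Reactants: 17 (4S,5S,9S)-9-(tert-butyldimethylsilyloxy)-4,8-dimethylspiro[4.5]dec-7-en-1-one
Product: 18 (4S,5S,9S)-9-(tert-butyldimethylsilyloxy)-4,8-dimethylspiro[4.5]dec-7-ene-1-carbonitrile (both C1 epimers)
Conditions: TosMIC, t-BuOK, DME–t-BuOH, 0 → 40 °C
Reagents that add atoms: 4-toluenesulfonylmethyl isocyanide (TosMIC), Cc1ccc(cc1)S(=O)(=O)C[N+]#[C-]
Why: Van Leusen reductive cyanation turns a ketone into the homologous nitrile in one step and is known to work on cyclopentanones with a quaternary α-carbon such as 17-oxo steroids; the C1 configuration is not controlled here and does not need to be.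

Step 11
Reactants: 18 (4S,5S,9S)-9-(tert-butyldimethylsilyloxy)-4,8-dimethylspiro[4.5]dec-7-ene-1-carbonitrile
Product: 20 1-[(1S,4S,5S,9S)-9-(tert-butyldimethylsilyloxy)-4,8-dimethylspiro[4.5]dec-7-en-1-yl]ethan-1-one, via lithio ketimine 19 (not isolated)
Conditions: MeLi, Et2O, 0 °C → rt; aq. AcOH–THF; then NaOMe (cat.), MeOH, rt
Reagents that add atoms: methyllithium, C[Li]; water, O
Why: Addition of methyllithium to the nitrile and hydrolysis of the ketimine give the methyl ketone, and methoxide then equilibrates C1 through the enolate toward the epimer whose acetyl group lies on the C6 face, trans to the C4 methyl group and away from C10 and the C9 silyloxy group, the same kind of thermodynamic control that favours 17β-acetyl steroids.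

Step 12
Reactants: 20 1-[(1S,4S,5S,9S)-9-(tert-butyldimethylsilyloxy)-4,8-dimethylspiro[4.5]dec-7-en-1-yl]ethan-1-one
Product: 21 ethyl (2E)-3-[(1R,4S,5S,9S)-9-(tert-butyldimethylsilyloxy)-4,8-dimethylspiro[4.5]dec-7-en-1-yl]but-2-enoate
Conditions: (EtO)2P(O)CH2CO2Et, NaH, THF, reflux
Reagents that add atoms: triethyl phosphonoacetate, CCOC(=O)CP(=O)(OCC)OCC
Why: Horner–Wadsworth–Emmons olefination of a hindered methyl ketone, known for 20-oxo steroids, places the ester trans to the bulky ring substituent (E), and any C1 epimerisation under the basic conditions only feeds the same favoured epimer.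

Step 13
Reactants: 21 ethyl (2E)-3-[(1R,4S,5S,9S)-9-(tert-butyldimethylsilyloxy)-4,8-dimethylspiro[4.5]dec-7-en-1-yl]but-2-enoate
Product: 22 (2E)-3-[(1R,4S,5S,9S)-9-(tert-butyldimethylsilyloxy)-4,8-dimethylspiro[4.5]dec-7-en-1-yl]but-2-en-1-ol
Conditions: i-Bu2AlH (2.5 equiv), CH2Cl2, −78 °C; aq. potassium sodium tartrate
Reagents that add atoms: none
Why: 1,2-Reduction of the enoate with i-Bu2AlH gives the (E)-allylic alcohol needed for hydroxyl-assisted hydrogenation and touches neither the silyl ether nor the alkenes.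

Step 14
Reactants: 22 (2E)-3-[(1R,4S,5S,9S)-9-(tert-butyldimethylsilyloxy)-4,8-dimethylspiro[4.5]dec-7-en-1-yl]but-2-en-1-ol
Product: 23 (3R)-3-[(1R,4S,5S,9S)-9-(tert-butyldimethylsilyloxy)-4,8-dimethylspiro[4.5]dec-7-en-1-yl]butan-1-ol
Conditions: H2 (100 bar), Ru(OAc)2[(R)-BINAP] (cat.), MeOH, rt
Reagents that add atoms: none
Why: Noyori hydrogenation of allylic alcohols, in which only the alkene next to the free hydroxyl group is taken up by ruthenium, so that C7=C8 survives as the remote alkene of geraniol does, and in which the (R)-BINAP complex adds hydrogen to the face of the (E)-alkene that gives (1'R), the sense known from geraniol to (S)-citronellol (the descriptor differs because ring carbon C1 outranks C2').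

Step 15
Reactants: 23 (3R)-3-[(1R,4S,5S,9S)-9-(tert-butyldimethylsilyloxy)-4,8-dimethylspiro[4.5]dec-7-en-1-yl]butan-1-ol
Product: 24 (3R)-3-[(1R,4S,5S,9S)-9-(tert-butyldimethylsilyloxy)-4,8-dimethylspiro[4.5]dec-7-en-1-yl]butyl 4-toluenesulfonate
Conditions: TsCl, Et3N, DMAP (cat.), CH2Cl2, 0 °C → rt
Reagents that add atoms: 4-toluenesulfonyl chloride, Cc1ccc(cc1)S(=O)(=O)Cl
Why: Routine sulfonylation activates the unhindered primary alcohol at C3' under conditions that spare the silyl ether and the alkene.

Step 16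
Reactants: 25 (R)-3-bromo-2-methylpropan-1-ol
Product: 26 [(2R)-3-bromo-2-methylpropoxy](tert-butyl)dimethylsilane
Conditions: TBSCl, imidazole, CH2Cl2, rt
Reagents that add atoms: tert-butyldimethylsilyl chloride, CC(C)(C)[Si](C)(C)Cl
Why: Routine silylation of the commercial chiral-pool bromo alcohol, whose stereocentre becomes C5' (S in the target, because CH2O then outranks the carbon chain) and is not touched.

Step 17
Reactants: 26 [(2R)-3-bromo-2-methylpropoxy](tert-butyl)dimethylsilane; 24 (3R)-3-[(1R,4S,5S,9S)-9-(tert-butyldimethylsilyloxy)-4,8-dimethylspiro[4.5]dec-7-en-1-yl]butyl 4-toluenesulfonate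
Product: 28 tert-butyl{[(2S,6R)-6-[(1R,4S,5S,9S)-9-(tert-butyldimethylsilyloxy)-4,8-dimethylspiro[4.5]dec-7-en-1-yl]-2-methylheptyl]oxy}dimethylsilane, via Grignard reagent 27 (not isolated)
Conditions: 26 (2 equiv), Mg, THF, reflux; then 24, Li2CuCl4 (cat.), THF, −20 → 0 °C
Reagents that add atoms: none
Why: Copper-catalysed alkyl–alkyl cross-coupling of a primary Grignard reagent with a primary tosylate forms C3'–C4' without touching any stereocentre, and γ-silyloxy Grignard reagents of this kind are well-known coupling partners.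

Step 18
Reactants: 28 tert-butyl{[(2S,6R)-6-[(1R,4S,5S,9S)-9-(tert-butyldimethylsilyloxy)-4,8-dimethylspiro[4.5]dec-7-en-1-yl]-2-methylheptyl]oxy}dimethylsilane
Product: 29 (2S,6R)-6-[(1R,4S,5S,9S)-9-hydroxy-4,8-dimethylspiro[4.5]dec-7-en-1-yl]-2-methylheptan-1-ol
Conditions: Bu4NF (3 equiv), THF, rt → 45 °C
Reagents that add atoms: none
Why: Fluoride cleaves both silyl ethers, the hindered allylic one on gentle warming, and nothing else in the molecule is sensitive to it.

Step 19
Reactants: 29 (2S,6R)-6-[(1R,4S,5S,9S)-9-hydroxy-4,8-dimethylspiro[4.5]dec-7-en-1-yl]-2-methylheptan-1-ol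
Product: 30 (2S,6R)-6-[(1R,4S,5S,9S)-9-hydroxy-4,8-dimethylspiro[4.5]dec-7-en-1-yl]-2-methylheptyl acetate (target)
Conditions: AcCl (1.05 equiv), 2,4,6-collidine, CH2Cl2, −78 °C
Reagents that add atoms: acetyl chloride, CC(=O)Cl
Why: At low temperature with a hindered base the unhindered primary alcohol is acylated far faster than the secondary allylic C9–OH, which is flanked by the C8 methyl group and the spiro centre, so the monoacetate should be the target.

Compound list

1 | ethyl (S)-lactate | C[C@H](O)C(=O)OCC | starting material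
2 | ethyl (2S)-2-(trimethylsilyloxy)propanoate | C[C@H](O[Si](C)(C)C)C(=O)OCC | intermediate
3 | 1-[(1S)-1-(trimethylsilyloxy)ethyl]cyclopropan-1-ol | C[C@H](O[Si](C)(C)C)C1(O)CC1 | intermediate
4 | 1-[(1S)-1-hydroxyethyl]cyclopropan-1-ol | C[C@H](O)C1(O)CC1 | intermediate
5 | (1S)-1-(1-hydroxycyclopropyl)ethyl methanesulfonate | C[C@H](OS(C)(=O)=O)C1(O)CC1 | intermediate
6 | (S)-2-methylcyclobutanone | O=C1CC[C@@H]1C | intermediate
7 | propargyl alcohol | C#CCO | starting material
8 | 2,3-dibromopropene | C=C(Br)CBr | starting material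
9 | 4-methyl-1-oxa-2-magnesacyclopent-3-ene (chelated alkenylmagnesium alkoxide) | CC1=C[Mg]OC1 | intermediate
10 | (2Z)-5-bromo-2-methylhexa-2,5-dien-1-ol | OC/C(C)=C\CC(Br)=C | intermediate
11 | lithium (2Z)-5-lithio-2-methylhexa-2,5-dien-1-olate | [Li]OC/C(C)=C\CC([Li])=C | intermediate
12 | (1R,2S)-1-[(4Z)-6-hydroxy-5-methylhexa-1,4-dien-2-yl]-2-methylcyclobutan-1-ol | OC/C(C)=C\CC(=C)[C@@]1(O)CC[C@@H]1C | intermediate
13 | (1R,2S)-2-methyl-1-[(4Z)-5-methyl-6-(triethylsilyloxy)hexa-1,4-dien-2-yl]-1-(triethylsilyloxy)cyclobutane | CC[Si](CC)(CC)OC/C(C)=C\CC(=C)[C@@]1(O[Si](CC)(CC)CC)CC[C@@H]1C | intermediate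
14 | (2Z)-2-methyl-5-[(1R,2S)-2-methyl-1-(triethylsilyloxy)cyclobutyl]hexa-2,5-dienal | O=C/C(C)=C\CC(=C)[C@@]1(O[Si](CC)(CC)CC)CC[C@@H]1C | intermediate
15 | zwitterion after C9–C10 bond formation: cyclohexenyl cation at C5, (9S)-oxygen bound to SnCl4, silyloxycyclobutane still intact | Cl[Sn-](Cl)(Cl)(Cl)O[C@H]1C[C+](CC=C1C)[C@@]2(O[Si](CC)(CC)CC)CC[C@@H]2C | intermediate
16 | (4S,5S,9S)-9-hydroxy-4,8-dimethylspiro[4.5]dec-7-en-1-one | O=C1CC[C@H](C)[C@@]12CC=C(C)[C@@H](O)C2 | intermediate
17 | (4S,5S,9S)-9-(tert-butyldimethylsilyloxy)-4,8-dimethylspiro[4.5]dec-7-en-1-one | O=C1CC[C@H](C)[C@@]12CC=C(C)[C@@H](O[Si](C)(C)C(C)(C)C)C2 | intermediate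
18 | (4S,5S,9S)-9-(tert-butyldimethylsilyloxy)-4,8-dimethylspiro[4.5]dec-7-ene-1-carbonitrile, both C1 epimers | N#CC1CC[C@H](C)[C@@]12CC=C(C)[C@@H](O[Si](C)(C)C(C)(C)C)C2 | intermediate
19 | N-lithio ketimine from 18 and MeLi, both C1 epimers | [Li]N=C(C)C1CC[C@H](C)[C@@]12CC=C(C)[C@@H](O[Si](C)(C)C(C)(C)C)C2 | intermediate
20 | 1-[(1S,4S,5S,9S)-9-(tert-butyldimethylsilyloxy)-4,8-dimethylspiro[4.5]dec-7-en-1-yl]ethan-1-one | CC(=O)[C@H]1CC[C@H](C)[C@@]12CC=C(C)[C@@H](O[Si](C)(C)C(C)(C)C)C2 | intermediate
21 | ethyl (2E)-3-[(1R,4S,5S,9S)-9-(tert-butyldimethylsilyloxy)-4,8-dimethylspiro[4.5]dec-7-en-1-yl]but-2-enoate | CCOC(=O)/C=C(\C)[C@H]1CC[C@H](C)[C@@]12CC=C(C)[C@@H](O[Si](C)(C)C(C)(C)C)C2 | intermediate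
22 | (2E)-3-[(1R,4S,5S,9S)-9-(tert-butyldimethylsilyloxy)-4,8-dimethylspiro[4.5]dec-7-en-1-yl]but-2-en-1-ol | OC/C=C(\C)[C@H]1CC[C@H](C)[C@@]12CC=C(C)[C@@H](O[Si](C)(C)C(C)(C)C)C2 | intermediate
23 | (3R)-3-[(1R,4S,5S,9S)-9-(tert-butyldimethylsilyloxy)-4,8-dimethylspiro[4.5]dec-7-en-1-yl]butan-1-ol | OCC[C@@H](C)[C@H]1CC[C@H](C)[C@@]12CC=C(C)[C@@H](O[Si](C)(C)C(C)(C)C)C2 | intermediate
24 | (3R)-3-[(1R,4S,5S,9S)-9-(tert-butyldimethylsilyloxy)-4,8-dimethylspiro[4.5]dec-7-en-1-yl]butyl 4-toluenesulfonate | Cc1ccc(cc1)S(=O)(=O)OCC[C@@H](C)[C@H]1CC[C@H](C)[C@@]12CC=C(C)[C@@H](O[Si](C)(C)C(C)(C)C)C2 | intermediate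
25 | (R)-3-bromo-2-methylpropan-1-ol | OC[C@@H](C)CBr | starting material
26 | [(2R)-3-bromo-2-methylpropoxy](tert-butyl)dimethylsilane | CC(C)(C)[Si](C)(C)OC[C@@H](C)CBr | intermediate
27 | (2R)-3-(tert-butyldimethylsilyloxy)-2-methylpropylmagnesium bromide | CC(C)(C)[Si](C)(C)OC[C@@H](C)C[Mg]Br | intermediate
28 | tert-butyl{[(2S,6R)-6-[(1R,4S,5S,9S)-9-(tert-butyldimethylsilyloxy)-4,8-dimethylspiro[4.5]dec-7-en-1-yl]-2-methylheptyl]oxy}dimethylsilane | CC(C)(C)[Si](C)(C)OC[C@@H](C)CCC[C@@H](C)[C@H]1CC[C@H](C)[C@@]12CC=C(C)[C@@H](O[Si](C)(C)C(C)(C)C)C2 | intermediate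
29 | (2S,6R)-6-[(1R,4S,5S,9S)-9-hydroxy-4,8-dimethylspiro[4.5]dec-7-en-1-yl]-2-methylheptan-1-ol | OC[C@@H](C)CCC[C@@H](C)[C@H]1CC[C@H](C)[C@@]12CC=C(C)[C@@H](O)C2 | intermediate
30 | (2S,6R)-6-[(1R,4S,5S,9S)-9-hydroxy-4,8-dimethylspiro[4.5]dec-7-en-1-yl]-2-methylheptyl acetate | CC(=O)OC[C@@H](C)CCC[C@@H](C)[C@H]1CC[C@H](C)[C@@]12CC=C(C)[C@@H](O)C2 | target

Total step count: 19. Longest linear sequence: 17 steps (steps 1–3, 5–15 and 17–19).

Steps most likely to fail

**First, step 8.**
- What may go wrong: poor facial selectivity at the aldehyde carbon if tin does not hold both oxygens, so that C9–O ends on the C4 side of the new ring. C5 and both rings would still form as planned.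
- The fallback sets out from 14 and comes back at 16.
- The cyclisation is run as in step 8, and the C9 epimer that it then delivers, (4S,5S,9R)-9-hydroxy-4,8-dimethylspiro[4.5]dec-7-en-1-one F1, is collected.
- A Mitsunobu reaction (PPh3, DIAD, 4-nitrobenzoic acid, toluene, 0 °C) should invert the allylic carbinol centre by SN2 displacement, as it does for carveol-type 2-methylcyclohex-2-enols. The product should be (4S,5S,9S)-4,8-dimethyl-1-oxospiro[4.5]dec-7-en-9-yl 4-nitrobenzoate F2.
- K2CO3 in MeOH at rt then releases 16.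
- C9 is thus set by substitution and no longer by the cyclisation.

**Second, step 10.**
- What may go wrong: sluggish addition of the TosMIC anion to the carbonyl group next to the spiro centre, with enolisation and decay of the reagent taking over.
- The fallback sets out from 17 and comes back at 20, so it also bypasses step 11.
- KN(SiMe3)2 and PhNTf2 in THF at −78 °C, where only C2 can be deprotonated, should give (4S,5S,9S)-9-(tert-butyldimethylsilyloxy)-4,8-dimethylspiro[4.5]deca-1,7-dien-1-yl trifluoromethanesulfonate F3.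
- Stille coupling with tributyl(1-ethoxyvinyl)stannane (Pd(PPh3)4, LiCl, THF, reflux), well known for enol triflates next to quaternary carbons, should give tert-butyl{[(4S,5S,9S)-1-(1-ethoxyethenyl)-4,8-dimethylspiro[4.5]deca-1,7-dien-9-yl]oxy}dimethylsilane F4.
- Aqueous oxalic acid in THF hydrolyses F4 to 1-[(4S,5S,9S)-9-(tert-butyldimethylsilyloxy)-4,8-dimethylspiro[4.5]deca-1,7-dien-1-yl]ethan-1-one F5.
- Conjugate reduction with [(PPh3)CuH]6 in toluene at rt, followed by NaOMe in MeOH for the same C1 equilibration, gives 20.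

**Third, step 14.**
- What may go wrong: slow hydrogen uptake at the hindered trisubstituted alkene, migration of the double bond toward the aldehyde, or incomplete facial selectivity at C1'.
- The fallback sets out from 21 and comes back at 23, so it also bypasses step 13.
- Copper hydride generated from Cu(OAc)2, DTBM-SEGPHOS and polymethylhydrosiloxane (t-BuOH, toluene, 0 °C → rt) adds hydride only to the β-carbon C1' of the enoate, under ligand control. The ligand antipode is fixed by one trial with each hand.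
- This is the known asymmetric conjugate reduction of β,β-disubstituted enoates, and it should give ethyl (3R)-3-[(1R,4S,5S,9S)-9-(tert-butyldimethylsilyloxy)-4,8-dimethylspiro[4.5]dec-7-en-1-yl]butanoate F6.
- LiAlH4 in Et2O at 0 °C then gives 23.

Further compounds

F1 | step 8 | (4S,5S,9R)-9-hydroxy-4,8-dimethylspiro[4.5]dec-7-en-1-one | O=C1CC[C@H](C)[C@@]12CC=C(C)[C@H](O)C2
F2 | step 8 | (4S,5S,9S)-4,8-dimethyl-1-oxospiro[4.5]dec-7-en-9-yl 4-nitrobenzoate | O=C1CC[C@H](C)[C@@]12CC=C(C)[C@@H](OC(=O)c3ccc(cc3)[N+](=O)[O-])C2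
F3 | step 10 | (4S,5S,9S)-9-(tert-butyldimethylsilyloxy)-4,8-dimethylspiro[4.5]deca-1,7-dien-1-yl trifluoromethanesulfonate | FC(F)(F)S(=O)(=O)OC1=CC[C@H](C)[C@@]12CC=C(C)[C@@H](O[Si](C)(C)C(C)(C)C)C2
F4 | step 10 | tert-butyl{[(4S,5S,9S)-1-(1-ethoxyethenyl)-4,8-dimethylspiro[4.5]deca-1,7-dien-9-yl]oxy}dimethylsilane | C=C(OCC)C1=CC[C@H](C)[C@@]12CC=C(C)[C@@H](O[Si](C)(C)C(C)(C)C)C2
F5 | step 10 | 1-[(4S,5S,9S)-9-(tert-butyldimethylsilyloxy)-4,8-dimethylspiro[4.5]deca-1,7-dien-1-yl]ethan-1-one | CC(=O)C1=CC[C@H](C)[C@@]12CC=C(C)[C@@H](O[Si](C)(C)C(C)(C)C)C2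
F6 | step 14 | ethyl (3R)-3-[(1R,4S,5S,9S)-9-(tert-butyldimethylsilyloxy)-4,8-dimethylspiro[4.5]dec-7-en-1-yl]butanoate | CCOC(=O)C[C@@H](C)[C@H]1CC[C@H](C)[C@@]12CC=C(C)[C@@H](O[Si](C)(C)C(C)(C)C)C2
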